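(The earlier runs and the new flask stem from a simulated flask with made-up constants, noise included.)

Early in a run, substrate and partner make target at a pace that need not last, and the question is what happens to that pace once target has appeared.

| flask | substrate | partner | time |
|---|---|---|---|
| north | 0.100 M | 0.300 M |  |
| west | 0.300 M | 0.300 M |  |
| north-west | 0.100 M | 0.600 M |  |
| east | 0.0400 M | 0.240 M | 55 s |

| run | time / s | [target] / M |
|---|---|---|
| north run | 9.2 | 0.0147 |
| north run | 18 | 0.0292 |
| north run | 28 | 0.0430 |
| north run | 37 | 0.0540 |
| north run | 46 | 0.0617 |
| north run | 55 | 0.0683 |
| west run | 9.2 | 0.0550 |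
| west run | 18 | 0.1120 |
| west run | 28 | 0.1596 |
| west run | 37 | 0.1867 |
| west run | 46 | 0.2040 |
| west run | 55 | 0.2137 |
| north-west run | 9.2 | 0.0320 |
| north-west run | 18 | 0.0557 |
| north-west run | 28 | 0.0730 |
| north-west run | 37 | 0.0802 |
| north-west run | 46 | 0.0818 |
| north-west run | 55 | 0.0809 |

(scatter of a reading: 3 × 10⁻⁴ M)

- Overall: substrate + partner -> target.
- Constant volume, constant temperature.
- An order is taken over about fifteen percent of the charge, up and down.

1. the power of [partner] that the first rate follows, about the charge of the north run; measure it at two percent of substrate made into target
2. the power of [substrate] that the first rate follows, about the charge of the north run; measure it at two percent of substrate made into target (one fixed amount of target, the same in the runs compared)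
3. target in the east run at 55 s, as a share of the substrate charged

Divide the rate over an interval by the interval's mean [S][R], with S the substrate and R the partner, and call the result the specific rate. In the west run it is 0.0805 M⁻¹ s⁻¹ over the first interval, at a mean target of 0.0275 M. Over the second interval, at 0.0835 M, it rises to 0.138 M⁻¹ s⁻¹. A line through these two readings gives a plain constant k of 0.0522 M⁻¹ s⁻¹ and a slope a of 1.03 M⁻² s⁻¹. Two amounts then matter. One is their ratio k/a, 0.0507 M, called Pc: the crossover target, where the assisted path equals the plain one. The other is P̄, the mean target during a run. At one fixed target this law is first order in S and in R.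

The east run has partner in excess, so it is treated as pseudo-first-order, with the curve replaced by its means: the share made is 1 − exp(−k(1 + P̄/Pc)R̄t). Suppose half the substrate turns along a roughly straight rise; P̄ is then a quarter of the charge, 0.0100 M, and P̄/Pc is 0.197. This reckoning gives 54.6%, before any loss of target, which the last readings of the north-west run suggest by going from 0.0818 M to 0.0809 M, with a scatter of 3 × 10⁻⁴ M on each.

The forecast reads the rise as “target-assisted (autocatalytic-like) rate”. It gives orders of 1.1 in partner and 1.08 in substrate, and 47% for the east run, between 39% and 55%; the reckoning above stands higher.

The flask gives orders of 1.0 in partner and 1.0 in substrate, and 52.1% in the east run.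

    substrate + partner → target (0.05400 M⁻¹ s⁻¹)
    target + partner → side product (0.006720 M⁻¹ s⁻¹)
    target → decomposed product (0.001340 s⁻¹)
    substrate + partner + target → 2 target (1.120 M⁻² s⁻¹)

The assisted step lifts the east run: without it, that run gives 45.2% instead of 52.1%. Taking the mean as half the final target, P̄ in the east run is about 0.0104 M, so this reckoning multiplies the exponent −ln(1 − share) of the run without the step by 1.21. That estimate turns 45.2% into 51.7%.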